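Readings and results were generated by integration with constants of no real substance; the scatter is artificial.

Late in both earlier runs the isomer of the product dominated, with some target and starting material still unconverted, so I began there and reckoned back to the first moments.

| setting | north | south | flask |
|---|---|---|---|
| starting material | 0.15 M | 0.22 M | 0.30 M |
| protic impurity | 6 mM | 6 mM | 6.00 mM |
| remark | run made earlier | run made earlier |  |
| time |  |  | 30 min |

| run | time / min | target / % | isomer of the product / % | starting material / % |
|---|---|---|---|---|
| north | 2.50 | 23 | 20 | 44 |
| north | 8.00 | 21 | 42 | 27 |
| north | 12.0 | 12 | 59 | 24 |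
| north | 20.0 | 9 | 76 | 16 |
| north | 30.0 | 4 | 87 | 6 |
| north | 40.0 | 0 | 88 | 1 |
| south | 6.00 | 25 | 35 | 32 |
| south | 12.0 | 12 | 58 | 21 |
| south | 20.0 | 12 | 76 | 10 |
| south | 25.0 | 4 | 81 | 8 |
| south | 30.0 | 4 | 87 | 8 |
| south | 40.0 | 3 | 88 | 2 |

(standard deviation of a reading: 2 percentage points)



- ratio of target to isomer of the product at 2.0 s
- ratio of target to isomer of the product at 1.0 min
- ratio of target to isomer of the product at 30 min
- which of target and isomer of the product there is more of at 30 min

From 20.0 min to 30.0 min, summing both runs, target plus starting material decayed with a rate constant λ = 0.0759 min⁻¹. Within that pool, target stood at φ = 0.725 per starting material. North and south both read 4 % target and 87 % isomer at 30.0 min, so I carried percentages to the new flask: a ratio of 0.0460 at 30 min, with isomer ahead.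

For the start I used the first north reading. I let starting material A make target P at rate aA and isomer at bA, with target lost at dP. A logarithmic mean gave ∫A dt = 1.71 min, so, on my assumption that the early isomer came directly from starting material, b = 0.117 min⁻¹. I took ∫P dt as 0.667 of the reading times its time, or 0.383 min. Treating late target as stationary, d = a/φ, gave a = 0.195 min⁻¹. Dividing a by b removes time and gives 1.67.

The weak link was that stationarity, since late target falls with the pool. Then d = a/φ + λ, so a = 0.220 min⁻¹, and β = a/b = 1.88. This β is the branch ratio (selectivity factor): target made per isomer made from starting material, and so the ratio at the very start. I committed to that at 2.0 s, and bending it logarithmically toward the first reading gave 1.54 at 1.0 min.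

The forecast, slightly above my reckoning, said 2, 1.6 and 0.05, with isomer of the product ahead: “so the profiles look first-order in charge and should carry over to 0.30 M”.

The flask gave 2.04, 1.61 and 0.0507, with isomer of the product ahead, 86.2 % against 4.36 % of target.

    starting material ⇌ target (K = 0.648, k = 0.241 min⁻¹)
    starting material ⇌ isomer of the product (K = 75.0, k = 0.117 min⁻¹)
    target ⇌ isomer of the product (k = 0.0354 min⁻¹)
    starting material + protic impurity → quenched substrate (k = 14.4 M⁻¹ min⁻¹)
    starting material ⇌ dormant form (K = 0.203, k = 0.266 min⁻¹)

In this flask the ratio at 2.0 s is 2.04, where β read 1.88. That early ratio is held down by the direct reaction of starting material to isomer of the product, which is one part of the picture: the run with that step taken away, both ways, stands at 1690 at 2.0 s in place of 2.04. Isomer is therefore being made from the first moment, beside target and not just after it. The neighbour flask with 0.18 M of starting material, for which I took the same β, stands at 2.04 at 2.0 s.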